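**Plan**
- Retrosynthetic cuts, in order: the C8–CH2 bond between flavone ring A and the 4-hydroxybenzyl carbon; the three O-benzyl groups; the O1–C2 bond and C2=C3 unsaturation of ring C (back to a 2'-hydroxychalcone); the chalcone Cα=Cβ bond (aldol); two O–benzyl bonds of the acetophenone.
- Forward: ring A comes from phloroacetophenone and ring B from O-benzylisovanillin; the chalcone is made, ring C is closed and aromatised in one flask, the benzyl unit is joined to C8, and hydrogenolysis ends the route.
- Enabling feature: C8 of ring A lies ortho/ortho/para to three oxygens (O1, 7-O, 5-O) and only meta to the acyl carbon C4a–C4=O, so it is an arene nucleophile. The para-OH of the benzyl fragment lets its CH2 become the exocyclic carbon of a para-quinone methide, the electrophile/nucleophile pairing of the presumed biosynthesis.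
- Regiocontrol: the 5-O-benzyl group, turned toward C6 by the peri C4=O, shields C6 and leaves C8 open.
- Stereochemistry: the target has no stereogenic element, so nothing has to be set.

Key step: step 4

Remark on the chemistry: the target is achiral (no stereocentre, no stereogenic axis, no configurable double bond), so "single enantiomer" is taken to mean the single constitution shown. The (E)-alkene of the chalcone and the racemic C2 of the flavanone are transient and vanish on aromatisation of ring C.

**Step 1**
Reactants: 1 2',4',6'-trihydroxyacetophenone (phloroacetophenone)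
Product: 2 1-[2,4-bis(benzyloxy)-6-hydroxyphenyl]ethan-1-one
Conditions: BnBr (2.1 equiv), K2CO3 (2.2 equiv), DMF, 0 °C → rt
Reagents that add atoms: benzyl bromide, BrCc1ccccc1
Why: Williamson etherification; once the para-OH and one ortho-OH are benzylated, the remaining ortho-OH is locked in a hydrogen bond to the acetyl C=O and is too weakly nucleophilic to react, so alkylation should stop at the bis-ether.

**Step 2**
Reactants: 2 1-[2,4-bis(benzyloxy)-6-hydroxyphenyl]ethan-1-one; 3 3-(benzyloxy)-4-methoxybenzaldehyde (O-benzylisovanillin)
Product: 4 (E)-1-[2,4-bis(benzyloxy)-6-hydroxyphenyl]-3-[3-(benzyloxy)-4-methoxyphenyl]prop-2-en-1-one (2'-hydroxychalcone)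
Conditions: KOH (50% aq.), EtOH/THF, rt
Reagents that add atoms: none
Why: Claisen–Schmidt aldol condensation of a methyl ketone with a non-enolisable aldehyde; E1cB dehydration under thermodynamic control should give the conjugated (E)-enone.

**Step 3**
Reactants: 4 the (E)-2'-hydroxychalcone
Product: 6 5,7-bis(benzyloxy)-2-[3-(benzyloxy)-4-methoxyphenyl]-4H-chromen-4-one (tri-O-benzyldiosmetin), via rac-5,7-bis(benzyloxy)-2-[3-(benzyloxy)-4-methoxyphenyl]chroman-4-one 5 (not isolated)
Conditions: I2 (10 mol %), DMSO, 120–130 °C
Reagents that add atoms: none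
Why: I2/DMSO oxidative cyclisation of a 2'-hydroxychalcone: 6-endo-trig oxa-Michael closure of ring C gives the flavanone, α-iodination and loss of HI give the flavone, and DMSO reoxidises HI to I2 so that iodine stays catalytic and the benzyl ethers see little acid.

**Step 4**
Reactants: 6 5,7-bis(benzyloxy)-2-[3-(benzyloxy)-4-methoxyphenyl]-4H-chromen-4-one; 7 4-hydroxybenzyl alcohol
Product: 9 5,7-bis(benzyloxy)-2-[3-(benzyloxy)-4-methoxyphenyl]-8-(4-hydroxybenzyl)-4H-chromen-4-one, via 4-methylidenecyclohexa-2,5-dien-1-one (para-quinone methide) 8 (not isolated)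
Conditions: 7 (1.3 equiv, slow addition), TsOH·H2O (5 mol %), HFIP/CH2Cl2 4:1, 0 °C → rt
Reagents that add atoms: none
Why: Acid- and HFIP-assisted dehydration of 7 gives the para-quinone methide 8; its exocyclic CH2, activated by protonation or hydrogen bonding at the carbonyl oxygen, is attacked by C8 of ring A, and loss of the C8 proton rearomatises both rings (SEAr). The closest known reaction type is the Brønsted-acid/HFIP-promoted Friedel–Crafts benzylation of polyalkoxyarenes with para-hydroxybenzyl alcohols through para-quinone methides formed in situ, the laboratory counterpart of the presumed biosynthetic C-benzylation of flavonoid A rings. No ring is closed and no stereocentre is formed. The step needs C8 over C6: both carbons carry three oxygen donors, but C6 lies between two benzyloxy groups and the 5-O-benzyl group is turned toward it by peri repulsion with C4=O, whereas C8 has the unsubstituted ring oxygen O1 as neighbour, the same preference that halogenation of 5,7-dialkoxyflavones shows. It also needs ring A over ring B, over C3 and over the phenol ring of 7 and 9: ring A is the most electron-rich arene present because the carbonyl is only meta to C8, while ring B is conjugated to the electron-poor C2. Slow addition of 7 keeps the concentration of 8 low, which should suppress self-condensation of the quinone methide and a second benzylation.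

**Step 5**
Reactants: 9 5,7-bis(benzyloxy)-2-[3-(benzyloxy)-4-methoxyphenyl]-8-(4-hydroxybenzyl)-4H-chromen-4-one
Product: 10 5,7-dihydroxy-2-(3-hydroxy-4-methoxyphenyl)-8-(4-hydroxybenzyl)-4H-chromen-4-one (target, CNP0159308.0)
Conditions: H2 (1 atm), 10% Pd/C, THF/MeOH 1:1, rt, stopped at full debenzylation
Reagents that add atoms: none
Why: Catalytic hydrogenolysis of three aryl benzyl ethers; the diarylmethane C–C bond, the methyl ether and the vinylogous-ester C2=C3 bond of the flavone are expected to survive mild Pd/C conditions.

**Compound list**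
1 | 2',4',6'-trihydroxyacetophenone | CC(=O)c1c(O)cc(O)cc1O | starting material
2 | 1-[2,4-bis(benzyloxy)-6-hydroxyphenyl]ethan-1-one | CC(=O)c1c(O)cc(OCc2ccccc2)cc1OCc1ccccc1 | intermediate
3 | 3-(benzyloxy)-4-methoxybenzaldehyde | COc1ccc(C=O)cc1OCc1ccccc1 | starting material
4 | (E)-1-[2,4-bis(benzyloxy)-6-hydroxyphenyl]-3-[3-(benzyloxy)-4-methoxyphenyl]prop-2-en-1-one | COc1ccc(/C=C/C(=O)c2c(O)cc(OCc3ccccc3)cc2OCc2ccccc2)cc1OCc1ccccc1 | intermediate
5 | rac-5,7-bis(benzyloxy)-2-[3-(benzyloxy)-4-methoxyphenyl]chroman-4-one (racemic at C2) | COc1ccc(C2CC(=O)c3c(OCc4ccccc4)cc(OCc4ccccc4)cc3O2)cc1OCc1ccccc1 | intermediate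
6 | 5,7-bis(benzyloxy)-2-[3-(benzyloxy)-4-methoxyphenyl]-4H-chromen-4-one | COc1ccc(-c2cc(=O)c3c(OCc4ccccc4)cc(OCc4ccccc4)cc3o2)cc1OCc1ccccc1 | intermediate
7 | 4-hydroxybenzyl alcohol | OCc1ccc(O)cc1 | starting material
8 | 4-methylidenecyclohexa-2,5-dien-1-one (para-quinone methide) | C=C1C=CC(=O)C=C1 | intermediate
9 | 5,7-bis(benzyloxy)-2-[3-(benzyloxy)-4-methoxyphenyl]-8-(4-hydroxybenzyl)-4H-chromen-4-one | COc1ccc(-c2cc(=O)c3c(OCc4ccccc4)cc(OCc4ccccc4)c(Cc4ccc(O)cc4)c3o2)cc1OCc1ccccc1 | intermediate
10 | 5,7-dihydroxy-2-(3-hydroxy-4-methoxyphenyl)-8-(4-hydroxybenzyl)-4H-chromen-4-one | COc1ccc(-c2cc(=O)c3c(O)cc(O)c(Cc4ccc(O)cc4)c3o2)cc1O | target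

**Totals**
Total step count: 5. Longest linear sequence: 5 steps (1 → 2 → 4 → 6 → 9 → 10).

**Steps most likely to fail**

Step 4. The quinone methide may be taken up at C6 as well as at C8, may condense with itself, or may benzylate the product a second time. Fallback, setting out from 6: iodination with N-iodosuccinimide and catalytic TFA in MeCN should give 5,7-bis(benzyloxy)-2-[3-(benzyloxy)-4-methoxyphenyl]-8-iodo-4H-chromen-4-one F1, following the C8 preference of 5,7-dialkoxyflavones in halogenation. Zinc insertion into commercial 4-(benzyloxy)benzyl chloride (Zn dust, LiCl, THF) should give [4-(benzyloxy)benzyl]zinc chloride F2. Negishi coupling of F1 with F2 (Pd(OAc)2/SPhos, THF, rt to 50 °C) should give 5,7-bis(benzyloxy)-8-[4-(benzyloxy)benzyl]-2-[3-(benzyloxy)-4-methoxyphenyl]-4H-chromen-4-one F3. Hydrogenolysis under the conditions of step 5, now removing four benzyl groups, brings the route back at 10.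

Step 3. Hydrogen iodide formed in the flask may cleave the peri 5-O-benzyl ether, which would remove the C6 shielding needed in step 4, or the oxidation may stall at the flavanone stage. Fallback, setting out from 4: ring closure is done separately by base-mediated oxa-Michael addition (NaOAc, EtOH, reflux) and the flavanone 5 is isolated. It is then dehydrogenated by hydride abstraction with DDQ in dioxane at reflux, with no iodide or strong acid present, and the route is rejoined at 6. This fallback makes no compound outside the compound list (F0).

Step 5. Hydrogenation may run on into the C2=C3 bond of the pyranone ring, or the hindered 5- and 7-O-benzyl ethers may be removed incompletely. Fallback, setting out from 9: Lewis-acid debenzylation with BCl3 and pentamethylbenzene as benzyl-cation scavenger in CH2Cl2 at −78 °C. The non-chelated 4'-methyl ether should survive, and the scavenger keeps benzyl cations off the electron-rich rings. The route is rejoined directly at 10. This fallback makes no compound outside the compound list (F0).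

**Further compounds**
F1 | step 4 | 5,7-bis(benzyloxy)-2-[3-(benzyloxy)-4-methoxyphenyl]-8-iodo-4H-chromen-4-one | COc1ccc(-c2cc(=O)c3c(OCc4ccccc4)cc(OCc4ccccc4)c(I)c3o2)cc1OCc1ccccc1
F2 | step 4 | [4-(benzyloxy)benzyl]zinc chloride | Cl[Zn]Cc1ccc(OCc2ccccc2)cc1
F3 | step 4 | 5,7-bis(benzyloxy)-8-[4-(benzyloxy)benzyl]-2-[3-(benzyloxy)-4-methoxyphenyl]-4H-chromen-4-one | COc1ccc(-c2cc(=O)c3c(OCc4ccccc4)cc(OCc4ccccc4)c(Cc4ccc(OCc5ccccc5)cc4)c3o2)cc1OCc1ccccc1
F0 | step 3 | none | none
F0 | step 5 | none | none
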